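The flavanone is cut at C2–C1′ into a 6-prenylchromone and a chromenylboronic acid. An enantioselective rhodium-catalysed 1,4-addition joins them and sets C2. The plan rests on the 2,2-dimethylpyran ring fused to ring B. Its O1–C2(CH3)2–C3 segment is the intact skeleton of isobutylene oxide. C4, C4a and C8a are the 1,3-dielectrophile of an o-fluorobenzaldehyde. Reductive lithiation turns the epoxide into a C,O-dianion. In one flask its carbanion adds to the aldehyde, its tertiary alkoxide displaces fluoride, and an acid quench delivers the chromene. The precursor is plain 5-bromo-2-fluorobenzaldehyde.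

Key step: step 1

Remark: the target SMILES encodes the 2S flavanone. Locants O1–C8a in step 1 are those of the chromene unit. The sense of induction in step 6 is assigned by analogy with cyclic enones.

Step 1
Reactants: 1 5-bromo-2-fluorobenzaldehyde; 2 2,2-dimethyloxirane (isobutylene oxide)
Product: 6 6-bromo-2,2-dimethyl-2H-chromene, via β-lithioalkoxide 3 (not isolated), via dilithium diolate 4 (not isolated), via chroman-4-ol 5 (not isolated)
Conditions: 2, lithium 4,4′-di-tert-butylbiphenylide (LiDBB, 2 equiv), THF, −78 °C; 1, −78 °C → rt; KOt-Bu (2 equiv), 65 °C; TsOH·H2O (excess), PhMe, 80 °C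
Reagents that add atoms: none
Why: Electron transfer from LiDBB cleaves the less substituted C–O bond of 2 to give the C,O-dianion 3, whose carbanion adds to the aldehyde of 1 at −78 °C (C3–C4 bond) faster than it can exchange with the aryl bromide. After cation exchange with KOt-Bu the tertiary alkoxide of 4 attacks the fluorine-bearing carbon C8a and expels fluoride by addition–elimination (SNAr, O1–C8a bond), a 6-exo-trig closure of the pyran ring that is helped by the gem-dimethyl effect and by the inductive pull of the para bromine. The closest known reaction types are the 1,3-diol synthesis from β-lithioalkoxides and aldehydes, the cyclisation of 3-(2-fluorophenyl)propanolates to chromans and the acid dehydration of chroman-4-ols, here merged in one flask. The substrate secures the selectivity needed: the benzylic alkoxide could only close a four-membered ring, and fluoride is by far the better nucleofuge than bromide in SNAr. The carbinol stereocentre C4 forms without control and is erased when TsOH ionises 5 to the O1-stabilised benzylic cation, which can lose a proton only from C3 because C2 is quaternary.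

Step 2
Reactants: 6 6-bromo-2,2-dimethyl-2H-chromene
Product: 8 (2,2-dimethyl-2H-chromen-6-yl)boronic acid, via chromenyllithium 7 (not isolated)
Conditions: n-BuLi, THF, −78 °C; B(Oi-Pr)3, −78 °C → rt; 1 M HCl (aq), 0 °C
Reagents that add atoms: triisopropyl borate CC(C)OB(OC(C)C)OC(C)C; water O
Why: Bromine–lithium exchange at −78 °C is faster than any attack on the chromene, and trapping the aryllithium with a borate ester followed by hydrolysis is the standard borylation of aryl halides.

Step 3
Reactants: 9 2,4-dihydroxyacetophenone; 10 2-methylbut-3-en-2-ol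
Product: 11 1-[2,4-dihydroxy-5-(3-methylbut-2-enyl)phenyl]ethanone
Conditions: BF3·OEt2 (0.3 equiv), 1,4-dioxane, 25 °C
Reagents that add atoms: none
Why: Friedel–Crafts prenylation, in which BF3 ionises the tertiary allylic alcohol to the dimethylallyl cation and C5 of the resorcinol ring (ortho to 4-OH, para to 2-OH, less crowded than C3) attacks its primary terminus.

Step 4
Reactants: 11 1-[2,4-dihydroxy-5-(3-methylbut-2-enyl)phenyl]ethanone
Product: 12 1-[2-hydroxy-4-(methoxymethoxy)-5-(3-methylbut-2-enyl)phenyl]ethanone
Conditions: MOMCl (1.1 equiv), K2CO3, acetone, 0 °C → rt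
Reagents that add atoms: chloromethyl methyl ether COCCl
Why: Williamson-type O-alkylation, selective because the 2-OH is held in a hydrogen bond to the ketone while the more acidic free 4-OH is deprotonated and alkylated.

Step 5
Reactants: 12 1-[2-hydroxy-4-(methoxymethoxy)-5-(3-methylbut-2-enyl)phenyl]ethanone
Product: 14 7-(methoxymethoxy)-6-(3-methylbut-2-enyl)-4H-chromen-4-one, via enaminone 13 (not isolated)
Conditions: DMF-DMA, PhMe, 100 °C; evaporate; AcOH, 80 °C
Reagents that add atoms: N,N-dimethylformamide dimethyl acetal COC(OC)N(C)C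
Why: Enaminone route to chromones, in which the methyl ketone condenses with the amide acetal and the phenol then adds to the protonated enaminone and expels dimethylamine (addition–elimination), in an acid too weak to cleave the MOM acetal or protonate the prenyl alkene.

Step 6
Reactants: 14 7-(methoxymethoxy)-6-(3-methylbut-2-enyl)-4H-chromen-4-one; 8 (2,2-dimethyl-2H-chromen-6-yl)boronic acid
Product: 15 (2S)-2-(2,2-dimethyl-2H-chromen-6-yl)-7-(methoxymethoxy)-6-(3-methylbut-2-enyl)chroman-4-one
Conditions: [RhCl(C2H4)2]2 (1.5 mol %), (S)-MeO-F12-BIPHEP [(S)-2,2′-bis[bis(3,4,5-trifluorophenyl)phosphino]-6,6′-dimethoxy-1,1′-biphenyl, 3.3 mol %], aq KOH (10 mol %), PhMe, 25 °C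
Reagents that add atoms: none
Why: Hayashi–Miyaura reaction, in which the aryl-rhodium species inserts the activated C2=C3 bond of the chromone rather than the prenyl or chromene alkenes, and the electron-poor (S)-biaryl diphosphine shields one enone face in the sense known for cyclic enones, so that aryl transfer should set C2 as S before hydrolysis releases the ketone.

Step 7
Reactants: 15 (2S)-2-(2,2-dimethyl-2H-chromen-6-yl)-7-(methoxymethoxy)-6-(3-methylbut-2-enyl)chroman-4-one
Product: 16 dinklagin A, (2S)-2-(2,2-dimethyl-2H-chromen-6-yl)-7-hydroxy-6-(3-methylbut-2-enyl)chroman-4-one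
Conditions: HCl (0.5 M in MeOH), 25–40 °C
Reagents that add atoms: none
Why: Acid-catalysed transacetalisation should cleave the phenolic MOM acetal well before dilute acid protonates the trisubstituted alkene or opens the pyranone, so that C2 should keep its configuration.

Compound list
1 | 5-bromo-2-fluorobenzaldehyde | O=Cc1cc(Br)ccc1F | starting material
2 | 2,2-dimethyloxirane | CC1(C)CO1 | starting material
3 | lithium 1-lithio-2-methylpropan-2-olate | [Li]CC(C)(C)O[Li] | intermediate
4 | dilithium 1-(5-bromo-2-fluorophenyl)-3-methylbutane-1,3-diolate (racemic) | [Li]OC(CC(C)(C)O[Li])c1cc(Br)ccc1F | intermediate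
5 | 6-bromo-2,2-dimethylchroman-4-ol (racemic) | CC1(C)CC(O)c2cc(Br)ccc2O1 | intermediate
6 | 6-bromo-2,2-dimethyl-2H-chromene | CC1(C)C=Cc2cc(Br)ccc2O1 | intermediate
7 | (2,2-dimethyl-2H-chromen-6-yl)lithium | [Li]c1ccc2OC(C)(C)C=Cc2c1 | intermediate
8 | (2,2-dimethyl-2H-chromen-6-yl)boronic acid | CC1(C)C=Cc2cc(B(O)O)ccc2O1 | intermediate
9 | 2,4-dihydroxyacetophenone | CC(=O)c1ccc(O)cc1O | starting material
10 | 2-methylbut-3-en-2-ol | C=CC(C)(C)O | starting material
11 | 1-[2,4-dihydroxy-5-(3-methylbut-2-enyl)phenyl]ethanone | CC(=O)c1cc(CC=C(C)C)c(O)cc1O | intermediate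
12 | 1-[2-hydroxy-4-(methoxymethoxy)-5-(3-methylbut-2-enyl)phenyl]ethanone | CC(=O)c1cc(CC=C(C)C)c(OCOC)cc1O | intermediate
13 | (E)-3-(dimethylamino)-1-[2-hydroxy-4-(methoxymethoxy)-5-(3-methylbut-2-enyl)phenyl]prop-2-en-1-one | CN(C)/C=C/C(=O)c1cc(CC=C(C)C)c(OCOC)cc1O | intermediate
14 | 7-(methoxymethoxy)-6-(3-methylbut-2-enyl)-4H-chromen-4-one | O=c1ccoc2cc(OCOC)c(CC=C(C)C)cc12 | intermediate
15 | (2S)-2-(2,2-dimethyl-2H-chromen-6-yl)-7-(methoxymethoxy)-6-(3-methylbut-2-enyl)chroman-4-one | CC(C)=CCc1cc2c(cc1OCOC)O[C@H](c1ccc3c(c1)C=CC(C)(C)O3)CC2=O | intermediate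
16 | dinklagin A | CC(C)=CCc1cc2c(cc1O)O[C@H](c1ccc3c(c1)C=CC(C)(C)O3)CC2=O | target

Total steps: 7. Longest linear sequence: 5 steps (9 → 11 → 12 → 14 → 15 → 16, steps 3–7).

Steps most likely to fail

1. Step 1. Once the carbanion has added, the fluoroarene has lost its activating aldehyde, so the ring closure may stall. Bromine–lithium exchange or electron transfer to the aryl bromide may also erode the halide handle. The fallback makes the same two bonds in the reverse order by known chemistry. It sets out from 1. The fluoride is displaced while the ortho aldehyde still activates it, using the potassium alkoxide of 10 (KH, THF, 0 °C), to give 5-bromo-2-[(2-methylbut-3-en-2-yl)oxy]benzaldehyde F1. Wittig methylenation (Ph3PCH3Br, KOt-Bu, THF) gives 4-bromo-2-ethenyl-1-[(2-methylbut-3-en-2-yl)oxy]benzene F2. Ring-closing metathesis (second-generation Grubbs catalyst, CH2Cl2, 40 °C) comes back to the route at 6.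

2. Step 6. Insertion into the donor-substituted chromone may be slow, so that protodeboronation takes over. Reversible opening of the pyranone under the basic aqueous conditions may also erode the enantiomeric purity. The fallback sets out from 6. Lithiation to 7 and a DMF quench give 2,2-dimethyl-2H-chromene-6-carbaldehyde F3. Claisen–Schmidt condensation with 12 (KOH, EtOH, rt) gives (E)-3-(2,2-dimethyl-2H-chromen-6-yl)-1-[2-hydroxy-4-(methoxymethoxy)-5-(3-methylbut-2-enyl)phenyl]prop-2-en-1-one F4. Oxa-Michael cyclisation (NaOAc, EtOH, reflux) gives the racemic MOM-protected flavanone F5. Kinetic resolution by asymmetric transfer hydrogenation (Cp*RhCl[(R,R)-TsDPEN], HCO2H/Et3N, EtOAc, rt, stopped near half conversion) should reduce the 2R enantiomer to the (2R,4R)-cis-flavan-4-ol F6. The unreacted 2S ketone is separated, and this comes back to the route at 15.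

3. Step 3. The cation may attack with poor regiocontrol (C3 instead of C5, oxygen, or twice), and the acid may cyclise the ortho-prenylphenol onto its alkene. The fallback fixes the position with a halogen. It sets out from 9. Bromination (NBS, MeCN, 0 °C) gives 1-(5-bromo-2,4-dihydroxyphenyl)ethanone F7. Selective protection (MOMCl, K2CO3, acetone) gives 1-[5-bromo-2-hydroxy-4-(methoxymethoxy)phenyl]ethanone F8. Stille coupling with tributyl(3-methylbut-2-enyl)stannane (Pd(PPh3)4, DMF, 90 °C) comes back to the route at 12.

Further compounds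
F1 | step 1 | 5-bromo-2-[(2-methylbut-3-en-2-yl)oxy]benzaldehyde | C=CC(C)(C)Oc1ccc(Br)cc1C=O
F2 | step 1 | 4-bromo-2-ethenyl-1-[(2-methylbut-3-en-2-yl)oxy]benzene | C=CC(C)(C)Oc1ccc(Br)cc1C=C
F3 | step 6 | 2,2-dimethyl-2H-chromene-6-carbaldehyde | CC1(C)C=Cc2cc(C=O)ccc2O1
F4 | step 6 | (E)-3-(2,2-dimethyl-2H-chromen-6-yl)-1-[2-hydroxy-4-(methoxymethoxy)-5-(3-methylbut-2-enyl)phenyl]prop-2-en-1-one | CC(C)=CCc1cc(C(=O)/C=C/c2ccc3OC(C)(C)C=Cc3c2)c(O)cc1OCOC
F5 | step 6 | racemic 2-(2,2-dimethyl-2H-chromen-6-yl)-7-(methoxymethoxy)-6-(3-methylbut-2-enyl)chroman-4-one | CC(C)=CCc1cc2c(cc1OCOC)OC(c1ccc3c(c1)C=CC(C)(C)O3)CC2=O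
F6 | step 6 | (2R,4R)-2-(2,2-dimethyl-2H-chromen-6-yl)-7-(methoxymethoxy)-6-(3-methylbut-2-enyl)chroman-4-ol | CC(C)=CCc1cc2c(cc1OCOC)O[C@@H](c1ccc3c(c1)C=CC(C)(C)O3)C[C@H]2O
F7 | step 3 | 1-(5-bromo-2,4-dihydroxyphenyl)ethanone | CC(=O)c1cc(Br)c(O)cc1O
F8 | step 3 | 1-[5-bromo-2-hydroxy-4-(methoxymethoxy)phenyl]ethanone | CC(=O)c1cc(Br)c(OCOC)cc1O
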